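## The problem

Flemistrictin D is a 2,2-dimethyl-2H-chromene whose benzene ring carries no hydrogen. Going round from C8a (the carbon bound to the pyran oxygen) there is a free hydroxyl at C8, a methoxy group at C7, the 3-phenylpropanoyl group at C6, a second free hydroxyl at C5 and the pyran carbon at C4a. There is no stereocentre, so nothing has to be controlled in space and the whole difficulty is regiochemical. Four ring oxygens in three different states (pyran ether, two phenols, one methyl ether) and two carbon substituents must each reach the right carbon. The C5/C8 pair is a para-hydroquinone that air or any mild oxidant converts into the quinone. The C3=C4 bond is an electron-rich styrene-type alkene that tolerates neither strong acid, electrophiles, radicals nor light, and the acyl group sits in the crowded slot between the C5 hydroxyl and the C7 methoxy group. The feature that opens a convergent solution is the oxygen pattern itself. The run C8a(O)–C8(O)–C7(OMe)–C6(H) is what a ring-opened 3-methoxy-4-alkoxycyclobut-2-enone supplies (carbonyl carbon, C4, C3, C2). The remaining pair C4a(C)–C5(O) is a 1-siloxyalkyne whose prenyl substituent later becomes C4, C3 and C2 of the pyran ring.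

## Retrosynthesis

The last operation should only uncover the hydroquinone, so target 25 is traced to its bis(methoxymethyl) ether 24 by cutting the two acetal O–CH2 bonds. Acetals leave under dilute acid without any oxidant or reductant. Benzyl ethers would need a hydrogenolysis that also saturates C3=C4, and silyl ethers are incompatible with the acylation that precedes.

In 24 the aryl–carbonyl bond at C6 is cut, giving chromene 18 and the N-methoxy-N-methyl amide 21 (itself from acid chloride 19 and amine salt 20).

- An acid-mediated acylation is excluded by the chromene double bond.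
- A radical acylation at the quinone oxidation level would save a step. It would, however, have to attack the carbon next to the methoxy group, the electron-rich terminus of a vinylogous ester that a nucleophilic acyl radical avoids, on a chromophore that is itself photolabile.
- In 18, by contrast, C6–H is the only aromatic hydrogen and lies between two ether oxygens, so a directed metalation has nowhere else to go. The amide acyl donor stops at the ketone.

Chromene 18 is simplified by cutting the C5 acetal back to phenol 17 and then to silyl ether 16. This exchange is the price of the annulation, which necessarily delivers a silyl ether at C5. Such a group neither coordinates lithium nor stays on oxygen next to an aryllithium, whereas the acetal does both.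

In 16 the O1–C2 bond is cut and the C3=C4 unsaturation is returned to a prenyl side chain, giving ortho-prenylphenol 14. Against a metathesis cut of C3=C4 this has the advantage that the open-chain precursor needs no extra carbons or handles. The forward step is a dehydrogenative oxa-cyclization that must act at the benzylic position while the para-dioxygenated ring stays protected.

Phenol 14 is cut at three ring bonds, C8a–C4a, C5–C6 and C8a–C8, into cyclobutenone 5 (four ring carbons) and siloxyalkyne 9 (two ring carbons plus the prenyl group).

- Functionalising a preformed tri- or tetra-oxygenated arene would require several oxygenations and alkylations of uncertain regiochemistry.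
- Here each oxygen is placed by construction and arrives in a different state: free phenol at C8a (the one needed for pyran closure), silyl ether at C5, methyl ether at C7 and acetal at C8.
- An acetal rather than a silyl group is put on the cyclobutenone oxygen because a silyl group next to the newly formed phenol could wander between O8 and O8a.
- The forward reaction must open the four-membered ring with the alkoxy group rotating outward and must join ketene and alkyne in one orientation.

Siloxyalkyne 9 is cut at the O–Si bond and at the alkyne carbon remote from oxygen, which leads to ester 6 by a one-carbon homologation through an ynolate.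

Cyclobutenone 5 is traced through alcohol 4 (acetal O–CH2 bond) and enedione 3 (C4–H bond, a carbonyl reduction) to dimethyl squarate 1. The squarate already holds the four ring carbons with oxygen on each. One hydride and an acid-induced loss of methanol convert it into 3, in which the carbon destined to become C6 carries hydrogen.

## Roads not taken

Alternative 1: The cut is the C3=C4 bond. The second-generation Grubbs catalyst would join the styrene and the 1,1-dimethylallyl ether of diene A2 and close the pyran ring, giving chromenol A1.

- Merits: the ring closure is mild, neutral and about as well precedented as any step could be, and in that respect it is safer than the annulation chosen here.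
- Weak points: it forms the easiest bond of the molecule and leaves the hard part untouched. A1 lacks the C8 oxygen and the C6 acyl group and has two free positions, both flanked by two oxygens. The C8 oxygen would have to be introduced para to the C5 hydroxyl by an Elbs or Teuber oxidation through the quinone, followed by reduction and protection. A2 itself needs an ortho-vinyl group and a hindered tertiary allyl aryl ether on a phloroglucinol whose three oxygens must first be told apart.
- Comparison: the count would come out equal or longer. The chosen plan sets against the safer ring closure an arene whose four oxygens and single free position are fixed in one step.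

Alternative 2: The cut is C5–C4a, with C8–C8a made beforehand by adding the 6-lithio derivative of enol ether A5 to the reactive carbonyl of the same enedione 3. Heating the adduct A4 would open it to a dienylketene whose 6π closure gives chromane hydroquinone A3.

- Merits: this thermal ring expansion of 4-alkenyl-4-hydroxycyclobutenones is better documented than the annulation used here. It brings the pyran ring along, and after bis-protection and benzylic dehydrogenation it would reach 18 in a linear sequence about two steps shorter. In these respects it is the stronger road.
- Weak points: A5 is not an article of commerce and must be made and metalated. A3 is a free, air-sensitive hydroquinone. The ring arrives at the chromane level, so the C3=C4 bond has to be introduced late by hydride abstraction next to a hydroquinone that must be protected first.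
- Comparison: the chosen plan sets against it partners that come from purchasable materials in three steps and one step, the correct chromene oxidation level by a closure on a monophenol, and no free hydroquinone before the final step.

Alternative 3: The cut is the C8a–O1 bond. The tertiary alcohol of the (Z)-alkenyl methoxyquinone A7 would add 6-endo to the neighbouring quinone CH, and enolization would give chromene hydroquinone A6. A7 would come from a coumarin such as A8 by double methyl addition to the lactone and oxidation, so the ring oxygen "walks" from one ortho position to the other.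

- Merits: it is the shortest road. All ring carbons come from one purchasable arene, and A6 is only a bis-protection away from 18, perhaps three steps fewer than here.
- Weak points: the closure has to win against dehydration and Z/E isomerization of the allylic tertiary alcohol and against redox exchange between A6 and unreacted A7, which would deliver mixtures of hydroquinone and quinone. A regiochemically pure A8 is costly. After A6 the same protection and acylation steps are still required.
- Comparison: the chosen plan is longer. It offers in return that the position of every oxygen is fixed by the bond-forming events and that quinone-level intermediates are avoided.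

Key step: step 5

Remark: dimethyl squarate 1, ester 6, acid chloride 19 and amine salt 20 are taken as purchasable, and the final hydroquinone 25 is assumed to need handling under argon.

## Route

Step 1
Reactants: 1 dimethyl squarate (3,4-dimethoxycyclobut-3-ene-1,2-dione)
Product: 3 3-methoxycyclobut-3-ene-1,2-dione, via 4-hydroxy-2,3-dimethoxycyclobut-2-en-1-one 2 (not isolated)
Conditions: LiAlH(Ot-Bu)3, THF, −78 → 0 °C; dilute HCl work-up; crude 2, 12 M HCl (cat.), CH2Cl2, rt
Reagents that add atoms: water, O
Why: One hydride adds to one of the two equivalent vinylogous-ester carbonyls; acid then ionizes the allylic hydroxyl of 2, water is taken up at the methoxy-stabilized end of the cation and methanol is lost, a 1,3-oxygen transposition that leaves the former carbinol carbon as a vinylic CH (reduction/acid route from squarates to semisquarates).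

Step 2
Reactants: 3 3-methoxycyclobut-3-ene-1,2-dione
Product: 4 racemic 4-hydroxy-3-methoxycyclobut-2-en-1-one
Conditions: LiAlH(Ot-Bu)3 (1.0 equiv), THF, −78 °C; aq. potassium sodium tartrate
Reagents that add atoms: none
Why: The carbonyl next to the methoxy-bearing carbon is an isolated strained ketone while the other is the carbonyl of a vinylogous ester, so a bulky aluminium hydride at low temperature should add once and 1,2 at the former (regioselective mono-reduction of a cyclobutenedione); the new C4 stereocentre forms as the racemate, which is immaterial because step 5 destroys it.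

Step 3
Reactants: 4 racemic 4-hydroxy-3-methoxycyclobut-2-en-1-one
Product: 5 racemic 3-methoxy-4-(methoxymethoxy)cyclobut-2-en-1-one
Conditions: MOMCl, i-Pr2NEt, CH2Cl2, 0 °C → rt
Reagents that add atoms: chloromethyl methyl ether, COCCl
Why: Standard O-alkylation of a secondary alcohol to its methoxymethyl acetal; the amine base cannot enolize the ketone toward an antiaromatic cyclobutadienolate, and the acetal is chosen because it withstands heat, DDQ, fluoride and alkyllithium and cannot migrate to a neighbouring phenol.

Step 4
Reactants: 6 ethyl 4-methylpent-3-enoate
Product: 9 triisopropyl[(5-methylhex-4-en-1-yn-1-yl)oxy]silane, via lithium 1,1-dibromo-5-methylhexa-1,4-dien-2-olate 7 (not isolated), via lithium 5-methylhex-4-en-1-yn-1-olate 8 (not isolated)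
Conditions: CH2Br2, lithium 2,2,6,6-tetramethylpiperidide, THF, −78 °C; then 6; LiN(SiMe3)2; n-BuLi, −78 °C → rt; then i-Pr3SiCl, −78 °C → rt
Reagents that add atoms: dibromomethane, BrCBr; chlorotriisopropylsilane, CC(C)[Si](Cl)(C(C)C)C(C)C
Why: Kowalski ester homologation stopped at the ynolate: dibromomethyllithium adds to the ester, enolate 7 undergoes bromine–lithium exchange and a 1,2-shift of the prenyl group with loss of bromide to give ynolate 8, and the bulky chlorosilane silylates 8 on oxygen to the siloxyalkyne.

Step 5
Reactants: 5 racemic 3-methoxy-4-(methoxymethoxy)cyclobut-2-en-1-one; 9 triisopropyl[(5-methylhex-4-en-1-yn-1-yl)oxy]silane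
Product: 14 3-methoxy-2-(methoxymethoxy)-6-(3-methylbut-2-en-1-yl)-5-[(triisopropylsilyl)oxy]phenol, via vinylketene 10 (not isolated), via 4-alkenylcyclobutenone adduct 11 (not isolated), via dienylketene 12 (not isolated), via cyclohexa-2,4-dienone 13 (not isolated)
Conditions: 9 (1.3 equiv), toluene (0.3 M), argon, 80 °C then 110 °C
Reagents that add atoms: none
Why: Heating opens 5 by conrotatory 4π cleavage of the C1–C4 bond to vinylketene 10; the C4 alkoxy group is a donor and should rotate outward, leaving only hydrogen pointing inward at that terminus. The ketene adds the electron-rich alkyne 9 in a [2+2] cycloaddition in which the nucleophilic, prenyl-bearing alkyne carbon bonds to the ketene carbonyl carbon, which gives cyclobutenone 11 and with it the C8a–C4a and C5–C6 bonds. A second 4π opening of 11 gives dienylketene 12, whose thermal disrotatory 6π electrocyclization joins the ketene carbon to the alkoxy-bearing terminus (C8a–C8) and closes the benzene ring as dienone 13; tautomerization gives phenol 14. The closest known reaction type is the Danheiser benzannulation of cyclobutenones with triisopropylsiloxyalkynes to resorcinol monosilyl ethers, from which this case differs only in the two oxygen substituents on the four-membered ring. No stereocentre remains: the sp3 centres of 5, 11 and 13 are racemic and are erased by ring opening or tautomerization. Three selectivities are needed: the orientation of the [2+2] step, secured by the polarity of the siloxyalkyne; outward rotation at C4, secured by the donor character of the acetal oxygen; and reaction at the alkyne and not the prenyl alkene, secured by the far higher ketenophilicity of the ynol ether. The four ring oxygens emerge as free phenol (C8a), silyl ether (C5), methyl ether (C7) and acetal (C8).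

Step 6
Reactants: 14 3-methoxy-2-(methoxymethoxy)-6-(3-methylbut-2-en-1-yl)-5-[(triisopropylsilyl)oxy]phenol
Product: 16 triisopropyl{[7-methoxy-8-(methoxymethoxy)-2,2-dimethyl-2H-chromen-5-yl]oxy}silane, via ortho-quinone methide 15 (not isolated)
Conditions: DDQ (1.1 equiv), benzene, 80 °C
Reagents that add atoms: none
Why: Dehydrogenative cyclization of an ortho-prenylphenol: DDQ abstracts hydride from the benzylic, allylic CH2 of the electron-rich arene, loss of the phenolic proton gives quinone methide 15, and oxa-6π electrocyclization forms the O1–C2 bond and the 2H-pyran ring; both para oxygens are capped, so quinone formation is blocked.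

Step 7
Reactants: 16 triisopropyl{[7-methoxy-8-(methoxymethoxy)-2,2-dimethyl-2H-chromen-5-yl]oxy}silane
Product: 17 7-methoxy-8-(methoxymethoxy)-2,2-dimethyl-2H-chromen-5-ol
Conditions: Bu4NF, THF, 0 °C
Reagents that add atoms: none
Why: Fluoride cleaves the aryl silyl ether selectively; the acetal, the methyl ether and the chromene double bond are inert to it.

Step 8
Reactants: 17 7-methoxy-8-(methoxymethoxy)-2,2-dimethyl-2H-chromen-5-ol
Product: 18 7-methoxy-5,8-bis(methoxymethoxy)-2,2-dimethyl-2H-chromene
Conditions: MOMCl, i-Pr2NEt, CH2Cl2, 0 °C → rt
Reagents that add atoms: chloromethyl methyl ether, COCCl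
Why: Routine O-alkylation of a phenol; it installs at C5 a group that coordinates lithium and cannot shift to carbon, as required for the metalation that follows.

Step 9
Reactants: 19 3-phenylpropanoyl chloride; 20 N,O-dimethylhydroxylamine hydrochloride
Product: 21 N-methoxy-N-methyl-3-phenylpropanamide
Conditions: Et3N (2.2 equiv), CH2Cl2, 0 °C → rt
Reagents that add atoms: none
Why: N-acylation of the liberated amine by an acid chloride (Weinreb amide formation).

Step 10
Reactants: 18 7-methoxy-5,8-bis(methoxymethoxy)-2,2-dimethyl-2H-chromene; 21 N-methoxy-N-methyl-3-phenylpropanamide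
Product: 24 1-[7-methoxy-5,8-bis(methoxymethoxy)-2,2-dimethyl-2H-chromen-6-yl]-3-phenylpropan-1-one, via C6 aryllithium 22 (not isolated), via tetrahedral lithium chelate 23 (not isolated)
Conditions: n-BuLi (1.2 equiv), THF, −20 → 0 °C; then 21, −78 → 0 °C; aqueous work-up
Reagents that add atoms: none
Why: Directed ortho-metalation followed by Weinreb ketone synthesis: C6–H is the only aromatic hydrogen and lies between the C5 acetal and the C7 methoxy group, so lithiation to 22 is regiospecific, and the chelated adduct 23 does not collapse until work-up, which prevents a second addition.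

Step 11
Reactants: 24 1-[7-methoxy-5,8-bis(methoxymethoxy)-2,2-dimethyl-2H-chromen-6-yl]-3-phenylpropan-1-one
Product: 25 flemistrictin D, 1-(5,8-dihydroxy-7-methoxy-2,2-dimethyl-2H-chromen-6-yl)-3-phenylpropan-1-one
Conditions: 2 M HCl, MeOH, 40 °C, argon
Reagents that add atoms: none
Why: Acid-catalysed acetal exchange with methanol removes both methoxymethyl groups, the C5 one assisted by the neighbouring ketone; the acyl-deactivated chromene double bond should tolerate dilute methanolic acid, and exclusion of air protects the hydroquinone.

## Compound list

1 | dimethyl squarate (3,4-dimethoxycyclobut-3-ene-1,2-dione) | COC1=C(OC)C(=O)C1=O | starting material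
2 | racemic 4-hydroxy-2,3-dimethoxycyclobut-2-en-1-one | COC1=C(OC)C(=O)C1O | intermediate (not isolated)
3 | 3-methoxycyclobut-3-ene-1,2-dione | COC1=CC(=O)C1=O | intermediate
4 | racemic 4-hydroxy-3-methoxycyclobut-2-en-1-one | COC1=CC(=O)C1O | intermediate
5 | racemic 3-methoxy-4-(methoxymethoxy)cyclobut-2-en-1-one | COC1=CC(=O)C1OCOC | intermediate
6 | ethyl 4-methylpent-3-enoate | CCOC(=O)CC=C(C)C | starting material
7 | lithium 1,1-dibromo-5-methylhexa-1,4-dien-2-olate | [Li]OC(CC=C(C)C)=C(Br)Br | intermediate (not isolated)
8 | lithium 5-methylhex-4-en-1-yn-1-olate | [Li]OC#CCC=C(C)C | intermediate (not isolated)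
9 | triisopropyl[(5-methylhex-4-en-1-yn-1-yl)oxy]silane | CC(C)=CCC#CO[Si](C(C)C)(C(C)C)C(C)C | intermediate
10 | (3Z)-3-methoxy-4-(methoxymethoxy)buta-1,3-dien-1-one (acetal oxygen trans to the ketene carbon) | O=C=C/C(OC)=C/OCOC | intermediate (not isolated)
11 | racemic 4-[(Z)-1-methoxy-2-(methoxymethoxy)ethenyl]-2-(3-methylbut-2-en-1-yl)-3-[(triisopropylsilyl)oxy]cyclobut-2-en-1-one | O=C1C(CC=C(C)C)=C(O[Si](C(C)C)(C(C)C)C(C)C)C1/C(OC)=C/OCOC | intermediate (not isolated)
12 | (3E,5Z)-5-methoxy-6-(methoxymethoxy)-2-(3-methylbut-2-en-1-yl)-3-[(triisopropylsilyl)oxy]hexa-1,3,5-trien-1-one (ketene carbon and C5 cis across C3=C4) | O=C=C(CC=C(C)C)/C(O[Si](C(C)C)(C(C)C)C(C)C)=C\C(OC)=C\OCOC | intermediate (not isolated)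
13 | racemic 5-methoxy-6-(methoxymethoxy)-2-(3-methylbut-2-en-1-yl)-3-[(triisopropylsilyl)oxy]cyclohexa-2,4-dien-1-one | O=C1C(CC=C(C)C)=C(O[Si](C(C)C)(C(C)C)C(C)C)C=C(OC)C1OCOC | intermediate (not isolated)
14 | 3-methoxy-2-(methoxymethoxy)-6-(3-methylbut-2-en-1-yl)-5-[(triisopropylsilyl)oxy]phenol | COCOc1c(O)c(CC=C(C)C)c(O[Si](C(C)C)(C(C)C)C(C)C)cc1OC | intermediate
15 | (6Z)-3-methoxy-2-(methoxymethoxy)-6-(3-methylbut-2-en-1-ylidene)-5-[(triisopropylsilyl)oxy]cyclohexa-2,4-dien-1-one | O=C1C(OCOC)=C(OC)C=C(O[Si](C(C)C)(C(C)C)C(C)C)/C1=C/C=C(C)C | intermediate (not isolated)
16 | triisopropyl{[7-methoxy-8-(methoxymethoxy)-2,2-dimethyl-2H-chromen-5-yl]oxy}silane | COCOc1c(OC)cc(O[Si](C(C)C)(C(C)C)C(C)C)c2C=CC(C)(C)Oc12 | intermediate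
17 | 7-methoxy-8-(methoxymethoxy)-2,2-dimethyl-2H-chromen-5-ol | COCOc1c(OC)cc(O)c2C=CC(C)(C)Oc12 | intermediate
18 | 7-methoxy-5,8-bis(methoxymethoxy)-2,2-dimethyl-2H-chromene | COCOc1cc(OC)c(OCOC)c2OC(C)(C)C=Cc12 | intermediate
19 | 3-phenylpropanoyl chloride | O=C(Cl)CCc1ccccc1 | starting material
20 | N,O-dimethylhydroxylamine hydrochloride | CNOC.Cl | starting material
21 | N-methoxy-N-methyl-3-phenylpropanamide | CON(C)C(=O)CCc1ccccc1 | intermediate
22 | [7-methoxy-5,8-bis(methoxymethoxy)-2,2-dimethyl-2H-chromen-6-yl]lithium | [Li]c1c(OC)c(OCOC)c2OC(C)(C)C=Cc2c1OCOC | intermediate (not isolated)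
23 | racemic lithium 1-[7-methoxy-5,8-bis(methoxymethoxy)-2,2-dimethyl-2H-chromen-6-yl]-1-[methoxy(methyl)amino]-3-phenylpropan-1-olate | [Li]OC(CCc1ccccc1)(N(C)OC)c1c(OC)c(OCOC)c2OC(C)(C)C=Cc2c1OCOC | intermediate (not isolated)
24 | 1-[7-methoxy-5,8-bis(methoxymethoxy)-2,2-dimethyl-2H-chromen-6-yl]-3-phenylpropan-1-one | COCOc1c(C(=O)CCc2ccccc2)c(OC)c(OCOC)c2OC(C)(C)C=Cc12 | intermediate
25 | flemistrictin D, 1-(5,8-dihydroxy-7-methoxy-2,2-dimethyl-2H-chromen-6-yl)-3-phenylpropan-1-one | COc1c(O)c2c(c(O)c1C(=O)CCc1ccccc1)C=CC(C)(C)O2 | target

## Step count and least certain steps

Total: 11 steps. Longest linear sequence: 9 steps (steps 1, 2, 3, 5, 6, 7, 8, 10, 11, from 1 to 25); steps 4 and 9 are one-step side branches.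

**Step 5 (key step).**
- Risk: unproductive consumption of the vinylketene, by dimerization, by acylation of the product phenol, or by decomposition of the doubly oxygenated cyclobutenone before or after ring opening. The vinylogous-ester character of 5 raises the opening temperature, and the effect of the C4 alkoxy group on ketene reactivity has not been tested with this partner.
- Fallback: it sets out from 9 and returns at 16. Siloxyalkyne 9 would be heated with 3-methoxycyclobut-2-en-1-one F1 (the C4-unsubstituted partner, obtainable by O-methylation of cyclobutane-1,3-dione) to give 5-methoxy-2-(3-methylbut-2-en-1-yl)-3-[(triisopropylsilyl)oxy]phenol F2. DDQ would close the pyran to triisopropyl[(7-methoxy-2,2-dimethyl-2H-chromen-5-yl)oxy]silane F3. Lithiation with n-BuLi at C8, the position between the pyran oxygen and the methoxy group (C6 is screened by the bulky, non-coordinating silyl ether), followed by B(OMe)3 and H2O2, would give 7-methoxy-2,2-dimethyl-5-[(triisopropylsilyl)oxy]-2H-chromen-8-ol F4. MOMCl and i-Pr2NEt would convert F4 into 16.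
- The same detour would be taken if step 2 failed to deliver 4 cleanly through conjugate hydride addition to the unsubstituted enedione, since it needs neither 3, 4 nor 5.

**Step 4.**
- Risk: deprotonation of the β,γ-unsaturated ester at its doubly activated CH2 by the lithium carbenoid or amide in place of carbonyl addition, with return or conjugation of the ester and a low conversion to ynolate.
- Fallback: it sets out from 6 and returns at 9. Reduction of 6 with i-Bu2AlH at −78 °C would give 4-methylpent-3-enal F5. CBr4 and PPh3 would give 1,1-dibromo-5-methylhexa-1,4-diene F6 (Corey–Fuchs). Treatment of F6 with n-BuLi would give the lithium acetylide, which would be oxidized in the same flask by LiOOt-Bu to ynolate 8 and silylated with i-Pr3SiOTf to 9.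

**Step 6.**
- Risk: over-oxidation of the very electron-rich phenol (ring oxidation with loss of a protecting group) or intermolecular capture of the quinone methide before it cyclizes.
- Fallback: it sets out from 14 and returns at 16. PhSeCl in CH2Cl2 at −78 °C would effect 6-endo selenoetherification, the phenol oxygen attacking the tertiary carbon, to give racemic triisopropyl{[7-methoxy-8-(methoxymethoxy)-2,2-dimethyl-3-(phenylselanyl)-3,4-dihydro-2H-chromen-5-yl]oxy}silane F7. Oxidation with H2O2 and syn-elimination of the selenoxide toward C4 (C2 is quaternary) would give 16 without any hydride-abstracting oxidant.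

**Step 10.**
- Risk: proton transfer from the α-CH2 of the amide to the crowded, doubly ortho-substituted aryllithium, which would return 18, or slow acyl transfer that lets side reactions of the organolithium with the chromene double bond intervene.
- Fallback: it sets out from 18 (through the same aryllithium 22) and returns at 24. Compound 22 would be quenched with the far more electrophilic 3-phenylpropanal to give racemic 1-[7-methoxy-5,8-bis(methoxymethoxy)-2,2-dimethyl-2H-chromen-6-yl]-3-phenylpropan-1-ol F8, and Dess–Martin periodinane would oxidize F8 to 24.

## Further compounds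

F1 | step 5 | 3-methoxycyclobut-2-en-1-one | COC1=CC(=O)C1
F2 | step 5 | 5-methoxy-2-(3-methylbut-2-en-1-yl)-3-[(triisopropylsilyl)oxy]phenol | COc1cc(O)c(CC=C(C)C)c(O[Si](C(C)C)(C(C)C)C(C)C)c1
F3 | step 5 | triisopropyl[(7-methoxy-2,2-dimethyl-2H-chromen-5-yl)oxy]silane | COc1cc(O[Si](C(C)C)(C(C)C)C(C)C)c2C=CC(C)(C)Oc2c1
F4 | step 5 | 7-methoxy-2,2-dimethyl-5-[(triisopropylsilyl)oxy]-2H-chromen-8-ol | COc1cc(O[Si](C(C)C)(C(C)C)C(C)C)c2C=CC(C)(C)Oc2c1O
F5 | step 4 | 4-methylpent-3-enal | CC(C)=CCC=O
F6 | step 4 | 1,1-dibromo-5-methylhexa-1,4-diene | CC(C)=CCC=C(Br)Br
F7 | step 6 | racemic triisopropyl{[7-methoxy-8-(methoxymethoxy)-2,2-dimethyl-3-(phenylselanyl)-3,4-dihydro-2H-chromen-5-yl]oxy}silane | COCOc1c(OC)cc(O[Si](C(C)C)(C(C)C)C(C)C)c2CC([Se]c3ccccc3)C(C)(C)Oc12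
F8 | step 10 | racemic 1-[7-methoxy-5,8-bis(methoxymethoxy)-2,2-dimethyl-2H-chromen-6-yl]-3-phenylpropan-1-ol | COCOc1c(C(O)CCc2ccccc2)c(OC)c(OCOC)c2OC(C)(C)C=Cc12
A1 | alternative 1 | 7-methoxy-2,2-dimethyl-2H-chromen-5-ol | COc1cc(O)c2C=CC(C)(C)Oc2c1
A2 | alternative 1 | 5-methoxy-3-[(2-methylbut-3-en-2-yl)oxy]-2-vinylphenol | COc1cc(O)c(C=C)c(OC(C)(C)C=C)c1
A3 | alternative 2 | 7-methoxy-2,2-dimethylchromane-5,8-diol | COc1cc(O)c2c(c1O)OC(C)(C)CC2
A4 | alternative 2 | racemic 4-(6,6-dimethyl-5,6-dihydro-4H-pyran-2-yl)-4-hydroxy-3-methoxycyclobut-2-en-1-one | COC1=CC(=O)C1(O)C1=CCCC(C)(C)O1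
A5 | alternative 2 | 2,2-dimethyl-3,4-dihydro-2H-pyran | CC1(C)CCC=CO1
A6 | alternative 3 | 7-methoxy-2,2-dimethyl-2H-chromene-5,8-diol | COc1cc(O)c2C=CC(C)(C)Oc2c1O
A7 | alternative 3 | 2-[(Z)-3-hydroxy-3-methylbut-1-en-1-yl]-5-methoxycyclohexa-2,5-diene-1,4-dione | COC1=CC(=O)C(/C=C\C(C)(C)O)=CC1=O
A8 | alternative 3 | 6-hydroxy-7-methoxy-2H-chromen-2-one | COc1cc2OC(=O)C=Cc2cc1O
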